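## Retrosynthetic overview

1. The ring ketone comes from MnO2 oxidation of a macrocyclic allylic alcohol; the ten-membered ring is closed last by NiCl2/CrCl2 coupling of a 2-iodoallyl angelate with an aldehyde.
2. Key step: CrCl2-mediated allylation of an α-angeloyloxy aldehyde by an enantiopure 5-substituted 3-(bromomethyl)butenolide. One operation joins the halves, unveils the α-methylene lactone, sets the ring-fusion and carbinol carbons, and leaves free only the hydroxyl that is free in the target.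
3. Aldehyde half: (2E)-pent-2-en-4-yn-1-ol → 2-iodo diene → Sharpless epoxidation → Ti(OiPr)4/angelic acid opening with inversion (angelate stereocentre) → glycol cleavage.
4. Butenolide half: (R)-epichlorohydrin → enynol → Negishi carboalumination/ethylene oxide (E olefin) → Shi epoxidation → 2-(bromomethyl)acrylate → ring-closing metathesis.
5. Ring order: oxirane, butenolide, ten-membered carbocycle; the only protecting group is one primary silyl ether.

Assumption: germacrane locants are used (C1/C10 epoxide with the methyl on C10, C3 ketone, C4 exocyclic methylene, C5 angelate, C6 hydroxyl, C7/C8 lactone fusion with the oxygen on C8), and (R)-epichlorohydrin, (2E)-pent-2-en-4-yn-1-ol, angelic acid, 2-(bromomethyl)acrylic acid and the D-fructose-derived Shi ketone are bought.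

## Route

Step 1
Reactants: 1 (R)-epichlorohydrin
Product: 2 (2R)-1-chloro-5-(trimethylsilyl)pent-4-yn-2-ol
Conditions: TMSC≡CH, n-BuLi, THF, −78 °C; BF3·OEt2, then 1, −78 °C; H2O quench
Reagents that add atoms: (trimethylsilyl)acetylene, C#C[Si](C)(C)C
Why: BF3-promoted alkynylation of an epoxide (Yamaguchi type): the lithium acetylide opens the oxirane at its CH2 terminus by SN2, so the existing stereocentre (later C8) is untouched.

Step 2
Reactants: 2 chlorohydrin
Product: 4 (3R)-6-(trimethylsilyl)hex-1-en-5-yn-3-ol, via epoxide 3 (not isolated)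
Conditions: Me3S+ I− (4 equiv), n-BuLi (3.8 equiv), THF, −10 °C → rt
Reagents that add atoms: trimethylsulfonium iodide, C[S+](C)C.[I-]
Why: Corey–Chaykovsky-type one-carbon homologation: the alkoxide closes to epoxide 3, dimethylsulfonium methylide opens it at CH2 and a second ylide equivalent eliminates Me2S to give the vinyl carbinol without touching the stereocentre.

Step 3
Reactants: 4 silylated enynol
Product: 5 (3R)-hex-1-en-5-yn-3-ol
Conditions: K2CO3, MeOH, rt
Reagents that add atoms: none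
Why: Base-mediated methanolysis of the alkynyl C–Si bond (protodesilylation) frees the terminal alkyne needed for carbometalation.

Step 4
Reactants: 5 enynol
Product: 8 (3R,5E)-5-methylocta-1,5-diene-3,8-diol, via alkenylalane 6 (not isolated), via alanate 7 (not isolated)
Conditions: Me3Al (3 equiv), Cp2ZrCl2 (25 mol%), CH2Cl2, 0 °C → rt; evaporate; n-BuLi, THF/hexane, −78 °C; ethylene oxide, −78 → 0 °C; aq. KNaC4H4O6 (potassium sodium tartrate)
Reagents that add atoms: trimethylaluminium, C[Al](C)C; ethylene oxide, C1CO1; n-butyllithium, [Li]CCCC (stays in 7 only)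
Why: Negishi zirconium-catalysed carboalumination adds Me and Al syn across the terminal alkyne (Me on the internal carbon), fixing the E trisubstituted olefin, and the derived alkenylalanate opens ethylene oxide with retention of olefin geometry.

Step 5
Reactants: 8 diol
Product: 9 (3R,5E)-8-[(tert-butyldimethylsilyl)oxy]-5-methylocta-1,5-dien-3-ol
Conditions: TBSCl (1.05 equiv), imidazole, CH2Cl2, −20 → 0 °C
Reagents that add atoms: tert-butyldimethylsilyl chloride, CC(C)(C)[Si](C)(C)Cl
Why: Selective silylation: the primary hydroxyl reacts much faster than the secondary allylic one.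

Step 6
Reactants: 9 silyl ether
Product: 10 (2R)-1-[(2R,3R)-3-{2-[(tert-butyldimethylsilyl)oxy]ethyl}-2-methyloxiran-2-yl]but-3-en-2-ol
Conditions: D-fructose-derived Shi ketone (30 mol%), KHSO5 (as 2KHSO5·KHSO4·K2SO4), K2CO3, Bu4NHSO4, MeCN/CH2(OMe)2, aq. Na2B4O7 buffer, 0 °C
Reagents that add atoms: potassium peroxymonosulfate KHSO5, [K+].[O-]S(=O)(=O)OO
Why: Shi asymmetric epoxidation: the chiral dioxirane oxidises only the electron-rich trisubstituted E olefin through a spiro transition state and gives the (R,R)-epoxide (C1 and C10) under catalyst control; the monosubstituted vinyl group is far slower.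

Step 7
Reactants: 10 epoxy alcohol
Product: 11 (2R)-1-[(2R,3R)-3-{2-[(tert-butyldimethylsilyl)oxy]ethyl}-2-methyloxiran-2-yl]but-3-en-2-yl 2-(bromomethyl)prop-2-enoate
Conditions: 2-(bromomethyl)acrylic acid, (COCl)2, cat. DMF, CH2Cl2, 0 °C → rt, evaporate; then 10, 2,6-di-tert-butyl-4-methylpyridine, CH2Cl2, −20 → 0 °C
Reagents that add atoms: 2-(bromomethyl)prop-2-enoic acid, OC(=O)C(=C)CBr (delivered as its chloride, ClC(=O)C(=C)CBr)
Why: Acylation of the secondary alcohol by an acid chloride, with a hindered base that scavenges HCl (protecting the epoxide) but cannot displace the allylic bromide; no stereocentre is touched.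

Step 8
Reactants: 11 bromomethylacrylate ester
Product: 12 (5R)-3-(bromomethyl)-5-{[(2R,3R)-3-{2-[(tert-butyldimethylsilyl)oxy]ethyl}-2-methyloxiran-2-yl]methyl}furan-2(5H)-one
Conditions: second-generation Grubbs catalyst (H2IMes)(PCy3)Cl2Ru=CHPh (10 mol%), toluene, 80 °C, 5 mM
Reagents that add atoms: none
Why: Ring-closing metathesis between the vinyl carbinol and the acrylate olefin closes the five-membered butenolide; the bromine sits gamma to ruthenium in the metallacycle and cannot β-eliminate.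

Step 9
Reactants: 13 (2E)-pent-2-en-4-yn-1-ol
Product: 15 (2E)-4-iodopenta-2,4-dien-1-ol, via vinylstannane 14 (not isolated)
Conditions: Bu3SnH, Pd(PPh3)2Cl2 (2 mol%), THF, 0 °C → rt; then I2, CH2Cl2, 0 °C; aq. Na2S2O3
Reagents that add atoms: tributyltin hydride, CCCC[SnH](CCCC)CCCC (tin stays in 14 only); iodine, [I][I]
Why: Palladium-catalysed syn-hydrostannation of a conjugated terminal enyne puts tin on the internal alkyne carbon, and iododestannylation then occurs with retention to give the 2-iodo-1,3-diene.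

Step 10
Reactants: 15 iododienol
Product: 16 [(2R,3S)-3-(1-iodoethenyl)oxiran-2-yl]methanol
Conditions: Ti(OiPr)4 (10 mol%), D-(−)-diethyl tartrate (12 mol%), t-BuOOH (2 equiv), 4 Å MS, CH2Cl2, −20 °C
Reagents that add atoms: tert-butyl hydroperoxide, CC(C)(C)OO
Why: Sharpless asymmetric epoxidation touches only the allylic-alcohol olefin; D-(−)-tartrate gives the enantiomer spatially analogous to the (2R,3R)-3-alkyl series (the C3 descriptor reads S because of the iodovinyl group).

Step 11
Reactants: 16 epoxy alcohol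
Product: 17 (2R,3R)-1,2-dihydroxy-4-iodopent-4-en-3-yl (2Z)-2-methylbut-2-enoate
Conditions: angelic acid (1.5 equiv), Ti(OiPr)4 (1.5 equiv), CH2Cl2, rt
Reagents that add atoms: angelic acid, C/C=C(/C)C(=O)O
Why: Ti(OiPr)4-mediated C3-selective opening of a 2,3-epoxy alcohol by a carboxylic acid (Sharpless): the carboxylate attacks the allylic C3 by SN2 with inversion, which sets C5 and installs the angelate without an esterification that could isomerise it to the tiglate.

Step 12
Reactants: 17 diol angelate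
Product: 18 (2R)-3-iodo-1-oxobut-3-en-2-yl (2Z)-2-methylbut-2-enoate
Conditions: NaIO4, THF/pH 7 buffer, 0 °C, 20 min; extracted and used at once
Reagents that add atoms: none
Why: Malaprade glycol cleavage of the terminal 1,2-diol under neutral conditions gives the configurationally labile α-acyloxy aldehyde without base.

Step 13
Reactants: 12 bromomethylbutenolide; 18 α-angeloyloxy aldehyde
Product: 19 (1R,2R)-1-[(2R,3R)-2-{[(2R,3R)-3-{2-[(tert-butyldimethylsilyl)oxy]ethyl}-2-methyloxiran-2-yl]methyl}-4-methylidene-5-oxooxolan-3-yl]-1-hydroxy-3-iodobut-3-en-2-yl (2Z)-2-methylbut-2-enoate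
Conditions: CrCl2 (4 equiv, nickel-free), THF, 0 °C → rt; pH 7 phosphate buffer
Reagents that add atoms: none
Why: Nozaki–Hiyama-type chromium Barbier allylation (SE2′): the allylchromium from 12 attacks through the ring β-carbon in a closed chair transition state, anti to the C8 side chain (C7, trans lactone), and, as an E-type γ-substituted allyl reagent with the aldehyde residue equatorial, gives the C6 carbinol that is also the polar Felkin–Anh product relative to the C5 acyloxy group (matched pair).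

Step 14
Reactants: 19 allylation adduct
Product: 20 (1R,2R)-1-hydroxy-1-[(2R,3R)-2-{[(2R,3R)-3-(2-hydroxyethyl)-2-methyloxiran-2-yl]methyl}-4-methylidene-5-oxooxolan-3-yl]-3-iodobut-3-en-2-yl (2Z)-2-methylbut-2-enoate
Conditions: Bu4NF/AcOH (1:1), THF, 0 °C → rt
Reagents that add atoms: none
Why: Buffered fluoride desilylation removes the primary silyl ether under near-neutral conditions that spare the epoxide, the lactone and the angelate.

Step 15
Reactants: 20 diol
Product: 21 (1R,2R)-1-hydroxy-3-iodo-1-[(2R,3R)-2-{[(2R,3R)-2-methyl-3-(2-oxoethyl)oxiran-2-yl]methyl}-4-methylidene-5-oxooxolan-3-yl]but-3-en-2-yl (2Z)-2-methylbut-2-enoate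
Conditions: TEMPO (20 mol%), PhI(OAc)2 (1.2 equiv), CH2Cl2, rt
Reagents that add atoms: none
Why: Oxoammonium (TEMPO) oxidation is selective for the primary alcohol over the hindered secondary C6 hydroxyl and is neutral enough for the β,γ-epoxy aldehyde.

Step 16
Reactants: 21 iodo aldehyde
Product: 22 (1R,3RS,5S,6R,7R,8R,10R)-5-angeloyloxy-1,10-epoxy-3,6-dihydroxygermacra-4(15),11(13)-dien-12,8-olide
Conditions: CrCl2 (15 equiv), NiCl2 (0.2 equiv), DMSO, 3 mM, slow addition, rt
Reagents that add atoms: none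
Why: Nozaki–Hiyama–Kishi macrocyclisation: zerovalent nickel inserts into the C–I bond, transmetalation gives a vinyl species of trivalent chromium that adds only to the aldehyde at high dilution to close the C3–C4 bond; the new C3 carbinol configuration is irrelevant.

Step 17
Reactants: 22 macrocyclic allylic alcohol
Product: 23 (1R,5S,6R,7R,8R,10R)-5-angeloyloxy-1,10-epoxy-6-hydroxy-3-oxogermacra-4(15),11(13)-dien-12,8-olide (CNP0348992.5)
Conditions: MnO2 (activated, 30 equiv), CH2Cl2, rt
Reagents that add atoms: none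
Why: Chemoselective MnO2 oxidation of the allylic C3 alcohol (both epimers converge on the enone) leaves the non-allylic C6 hydroxyl and, being neutral, does not open the β,γ-epoxy ketone.

## Compound list

1 | (2R)-2-(chloromethyl)oxirane, (R)-epichlorohydrin | ClC[C@H]1CO1 | starting material
2 | (2R)-1-chloro-5-(trimethylsilyl)pent-4-yn-2-ol | ClC[C@H](O)CC#C[Si](C)(C)C | intermediate
3 | (2R)-2-[3-(trimethylsilyl)prop-2-yn-1-yl]oxirane | C1O[C@@H]1CC#C[Si](C)(C)C | intermediate (not isolated)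
4 | (3R)-6-(trimethylsilyl)hex-1-en-5-yn-3-ol | C=C[C@H](O)CC#C[Si](C)(C)C | intermediate
5 | (3R)-hex-1-en-5-yn-3-ol | C=C[C@H](O)CC#C | intermediate
6 | dimethylaluminium (3R,5E)-6-(dimethylalumanyl)-5-methylhexa-1,5-dien-3-olate | C=C[C@H](O[Al](C)C)C/C(C)=C/[Al](C)C | intermediate (not isolated)
7 | lithium butyl{(1E,4R)-4-[(dimethylalumanyl)oxy]-2-methylhexa-1,5-dien-1-yl}dimethylaluminate | [Li+].C=C[C@H](O[Al](C)C)C/C(C)=C/[Al-](C)(C)CCCC | intermediate (not isolated)
8 | (3R,5E)-5-methylocta-1,5-diene-3,8-diol | C=C[C@H](O)C/C(C)=C/CCO | intermediate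
9 | (3R,5E)-8-[(tert-butyldimethylsilyl)oxy]-5-methylocta-1,5-dien-3-ol | C=C[C@H](O)C/C(C)=C/CCO[Si](C)(C)C(C)(C)C | intermediate
10 | (2R)-1-[(2R,3R)-3-{2-[(tert-butyldimethylsilyl)oxy]ethyl}-2-methyloxiran-2-yl]but-3-en-2-ol | C=C[C@H](O)C[C@@]1(C)O[C@@H]1CCO[Si](C)(C)C(C)(C)C | intermediate
11 | (2R)-1-[(2R,3R)-3-{2-[(tert-butyldimethylsilyl)oxy]ethyl}-2-methyloxiran-2-yl]but-3-en-2-yl 2-(bromomethyl)prop-2-enoate | C=C[C@H](OC(=O)C(=C)CBr)C[C@@]1(C)O[C@@H]1CCO[Si](C)(C)C(C)(C)C | intermediate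
12 | (5R)-3-(bromomethyl)-5-{[(2R,3R)-3-{2-[(tert-butyldimethylsilyl)oxy]ethyl}-2-methyloxiran-2-yl]methyl}furan-2(5H)-one | BrCC1=C[C@@H](C[C@@]2(C)O[C@@H]2CCO[Si](C)(C)C(C)(C)C)OC1=O | intermediate
13 | (2E)-pent-2-en-4-yn-1-ol | OC/C=C/C#C | starting material
14 | (2E)-4-(tributylstannyl)penta-2,4-dien-1-ol | OC/C=C/C(=C)[Sn](CCCC)(CCCC)CCCC | intermediate (not isolated)
15 | (2E)-4-iodopenta-2,4-dien-1-ol | OC/C=C/C(I)=C | intermediate
16 | [(2R,3S)-3-(1-iodoethenyl)oxiran-2-yl]methanol | OC[C@H]1O[C@@H]1C(I)=C | intermediate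
17 | (2R,3R)-1,2-dihydroxy-4-iodopent-4-en-3-yl (2Z)-2-methylbut-2-enoate | OC[C@@H](O)[C@@H](OC(=O)/C(C)=C\C)C(I)=C | intermediate
18 | (2R)-3-iodo-1-oxobut-3-en-2-yl (2Z)-2-methylbut-2-enoate | O=C[C@@H](OC(=O)/C(C)=C\C)C(I)=C | intermediate
19 | (1R,2R)-1-[(2R,3R)-2-{[(2R,3R)-3-{2-[(tert-butyldimethylsilyl)oxy]ethyl}-2-methyloxiran-2-yl]methyl}-4-methylidene-5-oxooxolan-3-yl]-1-hydroxy-3-iodobut-3-en-2-yl (2Z)-2-methylbut-2-enoate | C=C1C(=O)O[C@H](C[C@@]2(C)O[C@@H]2CCO[Si](C)(C)C(C)(C)C)[C@H]1[C@@H](O)[C@@H](OC(=O)/C(C)=C\C)C(I)=C | intermediate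
20 | (1R,2R)-1-hydroxy-1-[(2R,3R)-2-{[(2R,3R)-3-(2-hydroxyethyl)-2-methyloxiran-2-yl]methyl}-4-methylidene-5-oxooxolan-3-yl]-3-iodobut-3-en-2-yl (2Z)-2-methylbut-2-enoate | C=C1C(=O)O[C@H](C[C@@]2(C)O[C@@H]2CCO)[C@H]1[C@@H](O)[C@@H](OC(=O)/C(C)=C\C)C(I)=C | intermediate
21 | (1R,2R)-1-hydroxy-3-iodo-1-[(2R,3R)-2-{[(2R,3R)-2-methyl-3-(2-oxoethyl)oxiran-2-yl]methyl}-4-methylidene-5-oxooxolan-3-yl]but-3-en-2-yl (2Z)-2-methylbut-2-enoate | C=C1C(=O)O[C@H](C[C@@]2(C)O[C@@H]2CC=O)[C@H]1[C@@H](O)[C@@H](OC(=O)/C(C)=C\C)C(I)=C | intermediate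
22 | (1R,3RS,5S,6R,7R,8R,10R)-5-angeloyloxy-1,10-epoxy-3,6-dihydroxygermacra-4(15),11(13)-dien-12,8-olide (C3 epimers) | C=C1C(=O)O[C@@H]2C[C@@]3(C)O[C@@H]3CC(O)C(=C)[C@H](OC(=O)/C(C)=C\C)[C@H](O)[C@@H]12 | intermediate
23 | (1R,5S,6R,7R,8R,10R)-5-angeloyloxy-1,10-epoxy-6-hydroxy-3-oxogermacra-4(15),11(13)-dien-12,8-olide, CNP0348992.5 | C=C1C(=O)O[C@@H]2C[C@@]3(C)O[C@@H]3CC(=O)C(=C)[C@H](OC(=O)/C(C)=C\C)[C@H](O)[C@@H]12 | target

## Step count, risks and fallbacks

Total step count: 17. Longest linear sequence: 13 steps (steps 1–8, then 13–17, from 1); the aldehyde half is 4 steps (9–12).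

**Step 13 (chromium allylation).** The α-acyloxy aldehyde 18 is fragile and can be reduced by divalent chromium. The chromium alkoxide formed next to the angelate could trigger acyl shift or translactonisation, and facial control rests on a matched but untested pair. Fallback: change from a Barbier reaction to an allylboration. Setting out from 12, B2pin2 with catalytic Pd2(dba)3 in toluene at 50 °C gives the pinacol allylboronate F1 (boron on the exocyclic CH2). F1 is isolable and adds to aldehyde 18 in toluene at room temperature through the same closed chair transition state, with no reducing metal and no basic alkoxide. Mild aqueous work-up returns the route at 19.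

**Step 16 (ten-membered ring closure).** The β,γ-epoxy aldehyde may be opened by the Lewis-acidic chromium salts or eliminate to the γ-hydroxy enal, and the ring strain is high. Fallback: postpone the epoxide until the ring is closed. Setting out from 9 (step 6 is skipped), acylation as in step 7 gives the 2-(bromomethyl)acrylate ester F2, and metathesis as in step 8 gives the olefinic bromomethylbutenolide F3. CrCl2 coupling with 18 gives the allylation adduct F4, buffered desilylation gives the diol F5, and TEMPO/PhI(OAc)2 gives the β,γ-unsaturated aldehyde F6. NiCl2/CrCl2 cyclisation of this sturdier substrate gives the macrocyclic triene diol F7. Shi epoxidation of F7 (only the trisubstituted ring olefin is electron-rich; same D-fructose-derived ketone) returns the route at 22. This moves the stereochemical risk to the late epoxidation, where the macrocycle conformation could oppose the catalyst.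

**Step 8 (ring-closing metathesis).** The acrylate olefin is 1,1-disubstituted, electron-poor and carries an allylic bromide, so ring closure may stall. Fallback: close the ring first and add the bromomethyl group afterwards. Setting out from 10, acryloyl chloride with iPr2NEt gives the acrylate F8, whose metathesis (an easy disubstituted olefin) gives the butenolide F9. Morita–Baylis–Hillman hydroxymethylation (aqueous formaldehyde, DABCO or PBu3) gives the 3-(hydroxymethyl)butenolide F10. Appel bromination (CBr4, PPh3, CH2Cl2, 0 °C) returns the route at 12.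

Further compounds
F1 | step 13 | (5R)-5-{[(2R,3R)-3-{2-[(tert-butyldimethylsilyl)oxy]ethyl}-2-methyloxiran-2-yl]methyl}-3-[(4,4,5,5-tetramethyl-1,3,2-dioxaborolan-2-yl)methyl]furan-2(5H)-one | CC1(C)OB(CC2=C[C@@H](C[C@@]3(C)O[C@@H]3CCO[Si](C)(C)C(C)(C)C)OC2=O)OC1(C)C
F2 | step 16 | (3R,5E)-8-[(tert-butyldimethylsilyl)oxy]-5-methylocta-1,5-dien-3-yl 2-(bromomethyl)prop-2-enoate | C=C[C@H](OC(=O)C(=C)CBr)C/C(C)=C/CCO[Si](C)(C)C(C)(C)C
F3 | step 16 | (5R)-3-(bromomethyl)-5-[(2E)-5-[(tert-butyldimethylsilyl)oxy]-2-methylpent-2-en-1-yl]furan-2(5H)-one | BrCC1=C[C@@H](C/C(C)=C/CCO[Si](C)(C)C(C)(C)C)OC1=O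
F4 | step 16 | (1R,2R)-1-[(2R,3R)-2-[(2E)-5-[(tert-butyldimethylsilyl)oxy]-2-methylpent-2-en-1-yl]-4-methylidene-5-oxooxolan-3-yl]-1-hydroxy-3-iodobut-3-en-2-yl (2Z)-2-methylbut-2-enoate | C=C1C(=O)O[C@H](C/C(C)=C/CCO[Si](C)(C)C(C)(C)C)[C@H]1[C@@H](O)[C@@H](OC(=O)/C(C)=C\C)C(I)=C
F5 | step 16 | (1R,2R)-1-hydroxy-1-[(2R,3R)-2-[(2E)-5-hydroxy-2-methylpent-2-en-1-yl]-4-methylidene-5-oxooxolan-3-yl]-3-iodobut-3-en-2-yl (2Z)-2-methylbut-2-enoate | C=C1C(=O)O[C@H](C/C(C)=C/CCO)[C@H]1[C@@H](O)[C@@H](OC(=O)/C(C)=C\C)C(I)=C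
F6 | step 16 | (1R,2R)-1-hydroxy-3-iodo-1-[(2R,3R)-2-[(2E)-2-methyl-5-oxopent-2-en-1-yl]-4-methylidene-5-oxooxolan-3-yl]but-3-en-2-yl (2Z)-2-methylbut-2-enoate | C=C1C(=O)O[C@H](C/C(C)=C/CC=O)[C@H]1[C@@H](O)[C@@H](OC(=O)/C(C)=C\C)C(I)=C
F7 | step 16 | (1(10)E,3RS,5S,6R,7R,8R)-5-angeloyloxy-3,6-dihydroxygermacra-1(10),4(15),11(13)-trien-12,8-olide | C=C1C(=O)O[C@@H]2C/C(C)=C/CC(O)C(=C)[C@H](OC(=O)/C(C)=C\C)[C@H](O)[C@@H]12
F8 | step 8 | (2R)-1-[(2R,3R)-3-{2-[(tert-butyldimethylsilyl)oxy]ethyl}-2-methyloxiran-2-yl]but-3-en-2-yl prop-2-enoate | C=C[C@H](OC(=O)C=C)C[C@@]1(C)O[C@@H]1CCO[Si](C)(C)C(C)(C)C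
F9 | step 8 | (5R)-5-{[(2R,3R)-3-{2-[(tert-butyldimethylsilyl)oxy]ethyl}-2-methyloxiran-2-yl]methyl}furan-2(5H)-one | O=C1C=C[C@@H](C[C@@]2(C)O[C@@H]2CCO[Si](C)(C)C(C)(C)C)O1
F10 | step 8 | (5R)-5-{[(2R,3R)-3-{2-[(tert-butyldimethylsilyl)oxy]ethyl}-2-methyloxiran-2-yl]methyl}-3-(hydroxymethyl)furan-2(5H)-one | OCC1=C[C@@H](C[C@@]2(C)O[C@@H]2CCO[Si](C)(C)C(C)(C)C)OC1=O
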